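**Plan**
- Cuts: in each enol-trione (syncarpic) ring, the two bonds flanking the C2=C3(OH) pair, namely C2–C1(=O) and C3–C4Me2. Then arene–C(=O)iPr, then the two C4–H bonds of a bis-coumarin, then its two pyranone rings.
- Enabling feature: the remaining ring run C1(=O)–C6Me2–C5(=O)–C4Me2 is, atom for atom, the ring of commercial 2,2,4,4-tetramethylcyclobutane-1,3-dione. C2–C3 is Cα–C(=O) of a 3-aryl-4-methylpentanoate whose carboxyl sits beside a flanking phenol oxygen, so it can be tied to that oxygen as a dihydrocoumarin (temporary ring, activated aryl ester, no protecting groups).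
- Forward order: the benzene ring is bought, then two pyranone rings (double Pechmann), both stereocentres, and the isobutyryl group. Last, both four-membered rings are expanded to six-membered rings while both lactones open and free the phenols.
- Stereochemistry: both R centres come from ligand-controlled CuH delivery of hydride to C4 and C10 of the flat bis-coumarin. Two catalyst-controlled events on one molecule drain the minor enantiomer into separable diastereomers. No later step breaks a bond at these carbons.

Key step: step 4

Assumption 1: the (R)-ligand is taken to deliver hydride to the face of C4/C10 that gives the R centres; if the sense is the opposite, the (S)-ligand is used and nothing else changes.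
Assumption 2: a lactone closed on the other flanking phenol oxygen (linear instead of angular bis-lactone) is no loss, because step 4 opens both lactones and frees all three phenols; the route is drawn for the angular isomer.

Step 1
Reactants: 1 phloroglucinol; 2 ethyl 4-methyl-3-oxopentanoate (2 equiv)
Product: 3 5-hydroxy-4,10-di(propan-2-yl)-2H,8H-pyrano[2,3-f]chromene-2,8-dione (angular bis-coumarin)
Conditions: 2 (2.2 equiv), MeSO3H, 25 → 70 °C
Reagents that add atoms: none
Why: Twofold von Pechmann condensation (transesterification, intramolecular hydroxyalkylation, dehydration): phloroglucinol is the most reactive phenol for this reaction, the second annulation should close head-to-tail to the angular isomer (attack at C8 with closure on O7 and attack at C6 with closure on O5 give the same compound), and two lactone rings deactivate the last position enough to hold the reaction at the bis stage.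

Step 2
Reactants: 3 angular bis-coumarin
Product: 5 (4R,10R)-5-hydroxy-4,10-di(propan-2-yl)-3,4,9,10-tetrahydro-2H,8H-pyrano[2,3-f]chromene-2,8-dione, via tris-O-pinacolboryl bis-enolate 4 (not isolated)
Conditions: CuCl/NaOt-Bu (10 mol %), (R)-DTBM-SEGPHOS (11 mol %), HBpin (3.5 equiv), PhMe, 0 °C → rt; aq NH4Cl; separation from the (4R,10S)/(4S,10R) diastereomers
Reagents that add atoms: none
Why: Ligand-controlled CuH conjugate reduction (asymmetric 1,4-hydroboration) of 4-substituted coumarins: L*Cu–H should deliver hydride to C4 and C10 from the face chosen by the ligand, the boron enolates block over-reduction of the aryl lactones until work-up, and the double catalyst-controlled event raises the enantiomeric purity of the R,R product (Horeau principle).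

Step 3
Reactants: 5 (4R,10R)-bis-dihydrocoumarin; 6 2-methylpropanoyl chloride
Product: 7 (4R,10R)-5-hydroxy-6-(2-methylpropanoyl)-4,10-di(propan-2-yl)-3,4,9,10-tetrahydro-2H,8H-pyrano[2,3-f]chromene-2,8-dione
Conditions: 6 (1.5 equiv), AlCl3 (3 equiv), CH2Cl2–MeNO2, 0 → 40 °C; cold 1 M HCl
Reagents that add atoms: none
Why: Friedel–Crafts acylation (direct, or by O-acylation and Fries shift) can only end at C6, the single free arene carbon, where the new ketone is locked by a hydrogen bond to the C5 hydroxyl, while C4 and C10 carry neither a leaving group nor an acidic hydrogen and should stay untouched at this temperature.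

Step 4
Reactants: 7 acylated (4R,10R)-bis-dihydrocoumarin; 8 2,2,4,4-tetramethylcyclobutane-1,3-dione (2 equiv)
Product: 11 (R,R)-myrtucommulone A, via bis-cyclobutanol aldol adduct 9 (not isolated), via bis-β-keto lactone 10 (not isolated)
Conditions: LiHMDS (3.2 equiv), THF, −78 °C; 8 (2.5 equiv), −78 → −30 °C; LiHMDS (2.5 equiv), −30 °C → rt; 1 M HCl, 0 °C
Reagents that add atoms: none
Why: Proposed new method: each lactone enolate (C3, C9) should add, anti to the neighbouring isopropyl group, to a carbonyl of 8, whose flanking CMe2 groups are tied back by the ca. 90° ring angle, and the cyclobutanolate of 9 should then cleave a ring C(O−)–CMe2 bond by retro-aldol fragmentation (release of the four-ring strain), which sets free regiospecifically the tetrasubstituted enolate Me2C=C(O−) of 10 while the second portion of base keeps the acidic C3–H/C9–H of the new β-keto lactone deprotonated. That enolate carbon is then acylated by the lactone carbonyl, directly or after E1cB loss of the aryloxide to an acylketene, in a 6-(enolendo)-exo-trig closure that expels the phenoxide, so the four ring carbons of 8 plus C3–C2 (C9–C8) become the six-membered ring, a net two-carbon ring expansion 4 → 6 that also opens the temporary lactone ring. The closest known reaction types are the base-induced ring cleavage of adducts of 8 with alkoxides, amines and organometallics, the alkoxide-induced Dieckmann closure of dimethylketene-derived 3,5-dioxo esters to hexamethylcyclohexane-1,3,5-trione, and the Baker–Venkataraman O→C acyl transfer from an aryl ester to a ketone enolate; joining them through a carbon nucleophile into one ring expansion is the new element. No new stereocentre survives, because C3 and C9 end as sp2 enol carbons, and C4/C10 should keep their configuration since none of their bonds is broken, they carry no acidic hydrogen, and the product rests as its syncarpate anion, which cannot lose the arene by retro-Michael cleavage. The step needs fragmentation of the aldolate rather than reversal or β-lactone formation, and reaction at the lactone CH2 groups rather than at the aryl ketone: the first is secured by ring strain and by the vinylogous-carboxylate product anion as thermodynamic sink, the second by the C5 phenoxide, which turns the isobutyryl group into an unreactive vinylogous carboxylate and whose own addition to 8 is reversible and unproductive.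

**Compound list** (4, 9 and 10 are drawn in neutral form)
1 | phloroglucinol (benzene-1,3,5-triol) | Oc1cc(O)cc(O)c1 | starting material
2 | ethyl 4-methyl-3-oxopentanoate | CCOC(=O)CC(=O)C(C)C | starting material
3 | 5-hydroxy-4,10-di(propan-2-yl)-2H,8H-pyrano[2,3-f]chromene-2,8-dione | Oc1cc2OC(=O)C=C(C(C)C)c2c2OC(=O)C=C(C(C)C)c12 | intermediate
4 | tris-O-pinacolboryl bis-enolate (5-OBpin, 2-OBpin and 8-OBpin ketene acetals, configuration at C4 and C10 as in 5) | CC1(C)OB(Oc2cc3OC(OB4OC(C)(C)C(C)(C)O4)=C[C@H](C(C)C)c3c3OC(OB4OC(C)(C)C(C)(C)O4)=C[C@H](C(C)C)c23)OC1(C)C | intermediate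
5 | (4R,10R)-5-hydroxy-4,10-di(propan-2-yl)-3,4,9,10-tetrahydro-2H,8H-pyrano[2,3-f]chromene-2,8-dione | Oc1cc2OC(=O)C[C@H](C(C)C)c2c2OC(=O)C[C@H](C(C)C)c12 | intermediate
6 | 2-methylpropanoyl chloride | CC(C)C(=O)Cl | starting material
7 | (4R,10R)-5-hydroxy-6-(2-methylpropanoyl)-4,10-di(propan-2-yl)-3,4,9,10-tetrahydro-2H,8H-pyrano[2,3-f]chromene-2,8-dione | Oc1c(C(=O)C(C)C)c2OC(=O)C[C@H](C(C)C)c2c2OC(=O)C[C@H](C(C)C)c12 | intermediate
8 | 2,2,4,4-tetramethylcyclobutane-1,3-dione | CC1(C)C(=O)C(C)(C)C1=O | starting material
9 | 3,9-bis(1-hydroxy-2,2,4,4-tetramethyl-3-oxocyclobutyl) derivative of 7 (3,4-trans and 9,10-trans; spatial arrangement at C4 and C10 as in 7) | Oc1c(C(=O)C(C)C)c2OC(=O)[C@@H](C3(O)C(C)(C)C(=O)C3(C)C)[C@H](C(C)C)c2c2OC(=O)[C@@H](C3(O)C(C)(C)C(=O)C3(C)C)[C@H](C(C)C)c12 | intermediate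
10 | 3,9-bis(2,2,4-trimethyl-3-oxopentanoyl) derivative of 7 (C3 and C9 labile; spatial arrangement at C4 and C10 as in 7) | Oc1c(C(=O)C(C)C)c2OC(=O)C(C(=O)C(C)(C)C(=O)C(C)C)[C@H](C(C)C)c2c2OC(=O)C(C(=O)C(C)(C)C(=O)C(C)C)[C@H](C(C)C)c12 | intermediate
11 | (R,R)-myrtucommulone A: 2,2'-{[2,4,6-trihydroxy-5-(2-methylpropanoyl)-1,3-phenylene]bis[(1R)-2-methylpropane-1,1-diyl]}bis(3-hydroxy-4,4,6,6-tetramethylcyclohex-2-ene-1,5-dione) | CC(C)C(=O)c1c(O)c([C@H](C2=C(O)C(C)(C)C(=O)C(C)(C)C2=O)C(C)C)c(O)c([C@H](C2=C(O)C(C)(C)C(=O)C(C)(C)C2=O)C(C)C)c1O | target

Total step count: 4. Longest linear sequence: 4 steps (1 → 3 → 5 → 7 → 11).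

**Steps most likely to fail**

1. Step 4.
   - Risk: addition of the β-branched enolate to a carbonyl between two quaternary carbons may be too slow to compete with collapse of the aryl ester enolate to a ketene. The aldolate may also close onto the lactone carbonyl (β-lactonisation) instead of fragmenting.
   - Fallback (known chemistry): it sets out from 8, which is isomerised with catalytic AlCl3 at about 140 °C to the β-lactone dimer of dimethylketene, 3,3-dimethyl-4-(propan-2-ylidene)oxetan-2-one F1. F1 is an acylating agent whose carbonyl has only one quaternary neighbour. The trilithiated form of 7 is C-acylated by two equivalents of it with acyl–oxygen cleavage, as ester anions are.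
   - Return: the fallback comes back to the route at 10, now isolated after a mild acid quench. Compound 10 is then closed to 11 in a separate flask with NaH in THF (Baker–Venkataraman/Dieckmann-type acyl transfer).

2. Step 2.
   - Risk: hydride transfer to a β-carbon that carries a branched alkyl group and faces a peri oxygen may be sluggish. Facial selectivity may be poor, and the aryl lactones may be reduced further.
   - Fallback: it sets out from 1, which is annulated twice with ethyl propiolate (ZnCl2, 100 °C) to 5-hydroxy-2H,8H-pyrano[2,3-f]chromene-2,8-dione F2. The stereocentres are then made by C–C instead of C–H bond formation at an unhindered β-carbon, by Cu(I)/chiral ferrocenyl diphosphine-catalysed conjugate addition of i-PrMgBr (the first equivalent deprotonates the phenol) at −78 °C.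
   - Return: the fallback comes back at 5.

3. Step 1.
   - Risk: the second annulation may stall, because the hindered isopropyl ketone of 2 has to react with a ring already deactivated by one lactone. Forcing conditions may instead drive a third annulation or closure in the linear sense.
   - Fallback: it sets out from 1 and is stepwise. A single Pechmann condensation with one equivalent of 2 at room temperature gives 5,7-dihydroxy-4-(propan-2-yl)-2H-chromen-2-one F3. The second ring is then built by a different bond-forming event, Pd(OAc)2/CF3CO2H trans-hydroarylation of ethyl 4-methylpent-2-ynoate followed by lactonisation.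
   - Return: the fallback comes back at 3.

Further compounds
F1 | step 4 | 3,3-dimethyl-4-(propan-2-ylidene)oxetan-2-one | CC(C)=C1OC(=O)C1(C)C
F2 | step 2 | 5-hydroxy-2H,8H-pyrano[2,3-f]chromene-2,8-dione | Oc1cc2OC(=O)C=Cc2c2OC(=O)C=Cc12
F3 | step 1 | 5,7-dihydroxy-4-(propan-2-yl)-2H-chromen-2-one | Oc1cc(O)c2c(c1)OC(=O)C=C2C(C)C
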